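**Retrosynthetic overview**

1. The strategy rests on ring B, the prenyl-bearing benzene ring (B1 CH2 bridge to ring A, B2 OH, B3 acetyl, B4 OH, B5 prenyl, B6 OMe): it is hexasubstituted with its three oxygens on the alternate carbons B2, B4 and B6.
2. Ring B is cut at B4–B5 and B1–B6 (ketene–ynol ether [2+2]) and at B3–B4 (6π closure), giving a 2-(ring-A-benzyl)-3-siloxycyclobutenone (C=O becomes B4, C–OSi becomes B2) and a prenylated methoxyalkyne (C–OMe becomes B6).
3. The cyclobutenone comes from the ring A propanoic acid by ketene/ethoxyacetylene cycloaddition, hydrolysis to the 1,3-dione enol and O-silylation; ring A itself comes from 2',6'-dihydroxy-4'-methoxyacetophenone by C-methylation, formylation, MOM protection and two-carbon homologation.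
4. The alkyne comes from chloroacetaldehyde dimethyl acetal and prenyl bromide; the B3 acetyl is added after the benzannulation by bromination, Stille coupling and hydrolysis, followed by deprotection.
5. Ring order: ring A is present from the start, the four-membered ring is built on its side chain, and ring B is formed last.

Key step: step 10

Assumption: the 2-substituted cyclobutane-1,3-dione is taken to rest as its more substituted enol 13, as simple 2-alkyl analogues do, so that O-silylation gives the 2-benzyl-3-siloxy isomer 14. Compounds 3, 12 and 20 are racemic; the target has no stereocentre.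

**Route**

Step 1
Reactants: 1 2',6'-dihydroxy-4'-methoxyacetophenone
Product: 2 2',6'-dihydroxy-4'-methoxy-3'-methylacetophenone
Conditions: MeI (1.0 equiv), NaOMe, MeOH, reflux
Reagents that add atoms: iodomethane, CI
Why: C-Methylation of the phloroglucinol-type phenoxide (soft carbon alkylation in a protic solvent) at one of the two equivalent free ring carbons, with a single equivalent of MeI to hold the reaction at the monomethyl stage.

Step 2
Reactants: 2 2',6'-dihydroxy-4'-methoxy-3'-methylacetophenone
Product: 4 3-acetyl-2,4-dihydroxy-6-methoxy-5-methylbenzaldehyde, via aryl(chloro)methyl methyl ether 3 (not isolated)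
Conditions: Cl2CHOMe, TiCl4, CH2Cl2, 0 °C; then 1 M HCl (aq)
Reagents that add atoms: dichloromethyl methyl ether, COC(Cl)Cl; water, O
Why: Rieche formylation at the only free ring carbon (ortho to OH and OMe, para to the second OH), the α-chloro ether 3 being hydrolysed on aqueous work-up; this electrophile leaves the ortho-hydroxyaryl methyl ketone alone, which a Vilsmeier reagent could convert into a chromone.

Step 3
Reactants: 4 3-acetyl-2,4-dihydroxy-6-methoxy-5-methylbenzaldehyde
Product: 5 3-acetyl-6-methoxy-2,4-bis(methoxymethoxy)-5-methylbenzaldehyde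
Conditions: MOMCl, iPr2NEt, CH2Cl2, 0 °C to rt
Reagents that add atoms: chloromethyl methyl ether, COCCl
Why: O-Alkylation of both hydrogen-bonded phenols with MOMCl (acetal-type ether formation under amine base), which masks them against acylation by the acid chloride and ketene of step 6.

Step 4
Reactants: 5 3-acetyl-6-methoxy-2,4-bis(methoxymethoxy)-5-methylbenzaldehyde; 6 benzyl (triphenylphosphoranylidene)acetate
Product: 7 benzyl (E)-3-[3-acetyl-6-methoxy-2,4-bis(methoxymethoxy)-5-methylphenyl]prop-2-enoate
Conditions: toluene, 90 °C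
Reagents that add atoms: none
Why: Wittig olefination with a stabilised ylide, which reacts with the aldehyde under neutral conditions and not with the twisted, doubly ortho-substituted aryl methyl ketone; the alkene geometry is irrelevant because the alkene is reduced next.

Step 5
Reactants: 7 benzyl (E)-3-[3-acetyl-6-methoxy-2,4-bis(methoxymethoxy)-5-methylphenyl]prop-2-enoate
Product: 8 3-[3-acetyl-6-methoxy-2,4-bis(methoxymethoxy)-5-methylphenyl]propanoic acid
Conditions: H2 (1 atm), Pd/C, EtOAc, rt
Reagents that add atoms: none
Why: Catalytic hydrogenation saturates the cinnamate alkene and hydrogenolyses the benzyl ester in one operation, while the hindered aryl ketone and the MOM ethers should survive in a neutral solvent at 1 atm.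

Step 6
Reactants: 8 3-[3-acetyl-6-methoxy-2,4-bis(methoxymethoxy)-5-methylphenyl]propanoic acid; 9 ethoxyacetylene
Product: 12 4-{[3-acetyl-6-methoxy-2,4-bis(methoxymethoxy)-5-methylphenyl]methyl}-3-ethoxycyclobut-2-en-1-one (racemic), via acid chloride 10 (not isolated), via ketene 11 (not isolated)
Conditions: 1-chloro-N,N,2-trimethylprop-1-en-1-amine, CH2Cl2, 0 °C; then added slowly to ethoxyacetylene (5 equiv), Et3N, CH2Cl2, 0 °C to rt
Reagents that add atoms: none
Why: The Ghosez chloroenamine gives the acid chloride without releasing HCl (which would threaten the MOM ethers), Et3N dehydrochlorinates it to the aldoketene 11, and the ketene–ynol ether [2+2] cycloaddition (Wasserman cyclobutenone synthesis) joins the unsubstituted alkyne carbon to the ketene carbonyl carbon; slow addition into excess ethoxyacetylene should suppress ketene dimerisation.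

Step 7
Reactants: 12 4-{[3-acetyl-6-methoxy-2,4-bis(methoxymethoxy)-5-methylphenyl]methyl}-3-ethoxycyclobut-2-en-1-one
Product: 13 2-{[3-acetyl-6-methoxy-2,4-bis(methoxymethoxy)-5-methylphenyl]methyl}-3-hydroxycyclobut-2-en-1-one
Conditions: 0.5 M HCl (aq), THF, 0 °C to rt
Reagents that add atoms: water, O
Why: Acid hydrolysis of the vinylogous ester, which protonates to a doubly oxygen-stabilised cyclobutenyl cation and should therefore react in acid dilute enough to spare the aryl MOM ethers; the 1,3-dione formed settles as its more substituted enol 13.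

Step 8
Reactants: 13 2-{[3-acetyl-6-methoxy-2,4-bis(methoxymethoxy)-5-methylphenyl]methyl}-3-hydroxycyclobut-2-en-1-one
Product: 14 2-{[3-acetyl-6-methoxy-2,4-bis(methoxymethoxy)-5-methylphenyl]methyl}-3-[(triisopropylsilyl)oxy]cyclobut-2-en-1-one
Conditions: TIPSCl, Et3N, CH2Cl2, 0 °C
Reagents that add atoms: chlorotriisopropylsilane, CC(C)[Si](Cl)(C(C)C)C(C)C
Why: O-Silylation of the strongly acidic vinylogous acid (pKa near 3) as its triethylammonium salt; both oxygens of the symmetric dionate give the same 2-benzyl-3-siloxycyclobutenone, and the bulky TIPS group should make this vinylogous silyl ester stable enough to handle.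

Step 9
Reactants: 15 chloroacetaldehyde dimethyl acetal; 16 prenyl bromide
Product: 18 1-methoxy-5-methylhex-4-en-1-yne, via lithium methoxyacetylide 17 (not isolated)
Conditions: LiNEt2 (3.2 equiv), THF, 0 °C; then prenyl bromide, DMPU, −20 °C to rt
Reagents that add atoms: none
Why: Double elimination (of methanol and HCl) from the chloroacetal and deprotonation by three equivalents of LiNEt2 give lithium methoxyacetylide in situ, which is alkylated in an SN2 reaction at the primary carbon of prenyl bromide in the presence of DMPU.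

Step 10
Reactants: 14 2-{[3-acetyl-6-methoxy-2,4-bis(methoxymethoxy)-5-methylphenyl]methyl}-3-[(triisopropylsilyl)oxy]cyclobut-2-en-1-one; 18 1-methoxy-5-methylhex-4-en-1-yne
Product: 23 1-[3-({4-hydroxy-2-methoxy-3-(3-methylbut-2-en-1-yl)-6-[(triisopropylsilyl)oxy]phenyl}methyl)-4-methoxy-2,6-bis(methoxymethoxy)-5-methylphenyl]ethanone (ring B: B2 OTIPS; B3 H; B4 OH; B5 prenyl; B6 OMe), via vinylketene 19 (not isolated), via vinylcyclobutenone 20 (not isolated), via dienylketene 21 (not isolated), via cyclohexadienone 22 (not isolated)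
Conditions: 18 (2 equiv), toluene, 110 °C, sealed tube; 14 added slowly
Reagents that add atoms: none
Why: Thermal 4π electrocyclic opening of 14 gives the 2-siloxyvinylketene 19, whose ketene C=C adds to the ynol ether 18 in a [2+2] cycloaddition that forms the B4–B5 and B1–B6 bonds in the 4-vinylcyclobutenone 20; a second 4π opening gives the dienylketene 21. Ring B then closes by thermal disrotatory 6π electrocyclisation of 21 at B3–B4, and the cyclohexa-2,4-dienone 22 tautomerises to the phenol, so that the carbonyl oxygen of 14 becomes the B4 OH, the siloxy carbon becomes B2 and the ring CH2 becomes B3–H. The closest known reaction is the Danheiser benzannulation of cyclobutenones with alkoxy- and siloxyalkynes to resorcinol derivatives, and 3-alkoxycyclobutenones are known to enter the same cascade when alkoxyalkynes are thermolysed. No stereocentre is formed: the quaternary carbon of racemic 20 is lost on ring opening and 23 is achiral. The selectivity needed is the regiochemistry of the ketene–alkyne [2+2], which the polarisation of 18 secures: its oxygen-free carbon (the one bearing the prenyl CH2) is the nucleophilic end and bonds to the electrophilic ketene carbonyl carbon, which places OMe at B6 between the bridge and the prenyl group, and the ynol ether should also outcompete the isolated prenyl alkene and the ring A ketone for the ketene. Methoxy is chosen over ethoxy on the alkyne because it cannot lose an alkene by retro-ene reaction at this temperature, and the excess of 18 with slow addition of 14 should limit O-acylation of the product phenol by 19.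

Step 11
Reactants: 23 the B3–H phenol from step 10
Product: 24 1-[3-({5-bromo-4-hydroxy-2-methoxy-3-(3-methylbut-2-en-1-yl)-6-[(triisopropylsilyl)oxy]phenyl}methyl)-4-methoxy-2,6-bis(methoxymethoxy)-5-methylphenyl]ethanone (bromine at B3)
Conditions: NBS (1.0 equiv), CH2Cl2, −78 °C
Reagents that add atoms: N-bromosuccinimide, O=C1CCC(=O)N1Br
Why: Electrophilic aromatic bromination at the only free ring-B carbon B3, which is ortho to the free B4 hydroxyl and the B2 siloxy group and para to the B6 methoxy group and should therefore react with one equivalent of NBS at −78 °C faster than the prenyl alkene.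

Step 12
Reactants: 24 the B3 bromide; 25 tributyl(1-ethoxyvinyl)stannane
Product: 27 1-[3-({5-acetyl-4-hydroxy-2-methoxy-3-(3-methylbut-2-en-1-yl)-6-[(triisopropylsilyl)oxy]phenyl}methyl)-4-methoxy-2,6-bis(methoxymethoxy)-5-methylphenyl]ethanone (acetyl at B3), via 1-ethoxyvinyl arene 26 (not isolated)
Conditions: Pd(PtBu3)2 (cat), toluene, 90 °C; then 1 M HCl (aq), THF, rt
Reagents that add atoms: water, O
Why: Stille coupling: oxidative addition of zerovalent palladium carrying the bulky electron-rich PtBu3 ligand into the hindered electron-rich aryl bromide, transmetalation of the 1-ethoxyvinyl group from tin and reductive elimination give the enol ether 26, which brief dilute acid hydrolyses to the methyl ketone without touching the MOM or TIPS ethers.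

Step 13
Reactants: 27 the B3 acetyl compound
Product: 28 1-[3-({3-acetyl-2,4-dihydroxy-6-methoxy-5-(3-methylbut-2-en-1-yl)phenyl}methyl)-4-methoxy-2,6-bis(methoxymethoxy)-5-methylphenyl]ethanone
Conditions: Bu4NF, AcOH, THF, 0 °C
Reagents that add atoms: none
Why: Fluoride-induced cleavage of the aryl silyl ether, fast because the B2 phenoxide is stabilised by the ortho acetyl group; acetic acid buffers the phenoxide formed.

Step 14
Reactants: 28 the ring A bis-MOM ether
Product: 29 mallotojaponin B, 1-[3-({3-acetyl-2,4-dihydroxy-6-methoxy-5-(3-methylbut-2-en-1-yl)phenyl}methyl)-2,6-dihydroxy-4-methoxy-5-methylphenyl]ethanone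
Conditions: HCl (3 M, aq), MeOH, rt
Reagents that add atoms: none
Why: Acid-catalysed transacetalisation of the two MOM ethers to methanol, made easy by hydrogen bonding of the freed phenols to the ring A acetyl group; mild acid at room temperature should leave the prenyl group uncyclised and both methyl ethers intact.

**Compound list**

1 | 2',6'-dihydroxy-4'-methoxyacetophenone | CC(=O)c1c(O)cc(OC)cc1O | starting material
2 | 2',6'-dihydroxy-4'-methoxy-3'-methylacetophenone | CC(=O)c1c(O)cc(OC)c(C)c1O | intermediate
3 | 1-{3-[chloro(methoxy)methyl]-2,6-dihydroxy-4-methoxy-5-methylphenyl}ethanone (racemic, not isolated) | CC(=O)c1c(O)c(C)c(OC)c(C(Cl)OC)c1O | intermediate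
4 | 3-acetyl-2,4-dihydroxy-6-methoxy-5-methylbenzaldehyde | CC(=O)c1c(O)c(C)c(OC)c(C=O)c1O | intermediate
5 | 3-acetyl-6-methoxy-2,4-bis(methoxymethoxy)-5-methylbenzaldehyde | CC(=O)c1c(OCOC)c(C)c(OC)c(C=O)c1OCOC | intermediate
6 | benzyl (triphenylphosphoranylidene)acetate | O=C(C=P(c1ccccc1)(c1ccccc1)c1ccccc1)OCc1ccccc1 | starting material
7 | benzyl (E)-3-[3-acetyl-6-methoxy-2,4-bis(methoxymethoxy)-5-methylphenyl]prop-2-enoate | CC(=O)c1c(OCOC)c(C)c(OC)c(/C=C/C(=O)OCc2ccccc2)c1OCOC | intermediate
8 | 3-[3-acetyl-6-methoxy-2,4-bis(methoxymethoxy)-5-methylphenyl]propanoic acid | CC(=O)c1c(OCOC)c(C)c(OC)c(CCC(=O)O)c1OCOC | intermediate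
9 | ethoxyacetylene | CCOC#C | starting material
10 | 3-[3-acetyl-6-methoxy-2,4-bis(methoxymethoxy)-5-methylphenyl]propanoyl chloride (not isolated) | CC(=O)c1c(OCOC)c(C)c(OC)c(CCC(=O)Cl)c1OCOC | intermediate
11 | 3-[3-acetyl-6-methoxy-2,4-bis(methoxymethoxy)-5-methylphenyl]prop-1-en-1-one, the aldoketene (not isolated) | CC(=O)c1c(OCOC)c(C)c(OC)c(CC=C=O)c1OCOC | intermediate
12 | 4-{[3-acetyl-6-methoxy-2,4-bis(methoxymethoxy)-5-methylphenyl]methyl}-3-ethoxycyclobut-2-en-1-one (racemic) | CCOC1=CC(=O)C1Cc1c(OCOC)c(C(C)=O)c(OCOC)c(C)c1OC | intermediate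
13 | 2-{[3-acetyl-6-methoxy-2,4-bis(methoxymethoxy)-5-methylphenyl]methyl}-3-hydroxycyclobut-2-en-1-one | O=C1CC(O)=C1Cc1c(OCOC)c(C(C)=O)c(OCOC)c(C)c1OC | intermediate
14 | 2-{[3-acetyl-6-methoxy-2,4-bis(methoxymethoxy)-5-methylphenyl]methyl}-3-[(triisopropylsilyl)oxy]cyclobut-2-en-1-one | O=C1CC(O[Si](C(C)C)(C(C)C)C(C)C)=C1Cc1c(OCOC)c(C(C)=O)c(OCOC)c(C)c1OC | intermediate
15 | chloroacetaldehyde dimethyl acetal | COC(CCl)OC | starting material
16 | prenyl bromide (1-bromo-3-methylbut-2-ene) | CC(C)=CCBr | starting material
17 | lithium methoxyacetylide (not isolated) | [Li]C#COC | intermediate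
18 | 1-methoxy-5-methylhex-4-en-1-yne | COC#CCC=C(C)C | intermediate
19 | 2-siloxyvinylketene from ring opening of 14 (not isolated) | O=C=C(Cc1c(OCOC)c(C(C)=O)c(OCOC)c(C)c1OC)C(=C)O[Si](C(C)C)(C(C)C)C(C)C | intermediate
20 | 4-benzyl-3-methoxy-2-prenyl-4-(1-siloxyvinyl)cyclobut-2-en-1-one, the [2+2] adduct (racemic, not isolated) | O=C1C(CC=C(C)C)=C(OC)C1(Cc1c(OCOC)c(C(C)=O)c(OCOC)c(C)c1OC)C(=C)O[Si](C(C)C)(C(C)C)C(C)C | intermediate
21 | dienylketene from ring opening of 20, siloxyvinyl group cis to the ketene carbon (not isolated) | O=C=C(CC=C(C)C)/C(OC)=C(/Cc1c(OCOC)c(C(C)=O)c(OCOC)c(C)c1OC)C(=C)O[Si](C(C)C)(C(C)C)C(C)C | intermediate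
22 | cyclohexa-2,4-dienone tautomer of 23 (not isolated) | O=C1CC(O[Si](C(C)C)(C(C)C)C(C)C)=C(Cc2c(OCOC)c(C(C)=O)c(OCOC)c(C)c2OC)C(OC)=C1CC=C(C)C | intermediate
23 | 1-[3-({4-hydroxy-2-methoxy-3-(3-methylbut-2-en-1-yl)-6-[(triisopropylsilyl)oxy]phenyl}methyl)-4-methoxy-2,6-bis(methoxymethoxy)-5-methylphenyl]ethanone | COc1c(C)c(OCOC)c(C(C)=O)c(OCOC)c1Cc1c(O[Si](C(C)C)(C(C)C)C(C)C)cc(O)c(CC=C(C)C)c1OC | intermediate
24 | B3 bromide of 23 | COc1c(C)c(OCOC)c(C(C)=O)c(OCOC)c1Cc1c(O[Si](C(C)C)(C(C)C)C(C)C)c(Br)c(O)c(CC=C(C)C)c1OC | intermediate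
25 | tributyl(1-ethoxyvinyl)stannane | CCCC[Sn](CCCC)(CCCC)C(=C)OCC | starting material
26 | B3 1-ethoxyvinyl compound (not isolated) | COc1c(C)c(OCOC)c(C(C)=O)c(OCOC)c1Cc1c(O[Si](C(C)C)(C(C)C)C(C)C)c(C(=C)OCC)c(O)c(CC=C(C)C)c1OC | intermediate
27 | B3 acetyl compound with B2 OTIPS and ring A bis-MOM | COc1c(C)c(OCOC)c(C(C)=O)c(OCOC)c1Cc1c(O[Si](C(C)C)(C(C)C)C(C)C)c(C(C)=O)c(O)c(CC=C(C)C)c1OC | intermediate
28 | ring A bis-MOM ether of mallotojaponin B | COc1c(C)c(OCOC)c(C(C)=O)c(OCOC)c1Cc1c(O)c(C(C)=O)c(O)c(CC=C(C)C)c1OC | intermediate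
29 | mallotojaponin B | COc1c(C)c(O)c(C(C)=O)c(O)c1Cc1c(O)c(C(C)=O)c(O)c(CC=C(C)C)c1OC | target

**Step count**

Total: 14 steps. Longest linear sequence: 13 steps (steps 1–8 and 10–14 from compound 1); step 9 is a one-step branch.

**Steps most likely to fail**

Step 10 (benzannulation). The electrocyclic opening of the donor-stabilised 3-siloxycyclobutenone may be slow. The vinylketene may be intercepted by the flanking aryl ether oxygen of ring A, or may O-acylate the product phenol. The vinylogous silyl ester may also lose its silyl group before it reacts. The fallback gives up the benzannulation and joins two preformed acylphloroglucinol rings at the CH2 bridge, a known way to make methylene-bridged dimers of this family. It sets out from compounds 1 and 2 (with prenyl bromide 16) and comes back to the route at compound 29. Mannich reaction of 2 (aqueous CH2O, Me2NH, EtOH, rt) should give the Mannich base 1-{3-[(dimethylamino)methyl]-2,6-dihydroxy-4-methoxy-5-methylphenyl}ethanone F1. C-Prenylation of 1 with 16 (aqueous KOH, 0 °C) should give 1-[2,6-dihydroxy-4-methoxy-3-(3-methylbut-2-en-1-yl)phenyl]ethanone F3. Heating F1 with an excess of F3 (dioxane, reflux) should expel dimethylamine to form the ortho-quinone methide 2-acetyl-3-hydroxy-5-methoxy-4-methyl-6-methylidenecyclohexa-2,4-dien-1-one F2. F2 should alkylate the single free ring carbon of F3 and give 29 directly.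

Step 6 (ketene/ethoxyacetylene cycloaddition). The aldoketene may dimerise before the ynol ether traps it. The acyl chloride or ketene carbon may also be attacked by the neighbouring aryl ether oxygen with loss of a MOM group; the acid hydrolysis of step 7 adds a second exposure of these ethers. The fallback sets out from compound 5 and comes back at compound 13, replacing steps 4–7 by an organocatalytic reductive alkylation of a cyclic 1,3-dione. Aldehyde 5, cyclobutane-1,3-dione and Hantzsch ester (diethyl 2,6-dimethyl-1,4-dihydropyridine-3,5-dicarboxylate) with catalytic L-proline in CH2Cl2 at rt should undergo Knoevenagel condensation to the arylidene dione 2-{[3-acetyl-6-methoxy-2,4-bis(methoxymethoxy)-5-methylphenyl]methylidene}cyclobutane-1,3-dione F4. Conjugate hydride transfer to F4 in the same flask should give 13.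

Step 11 (bromination, with the coupling of step 12 that depends on it). Bromonium formation at the prenyl alkene with capture by the neighbouring B4 phenol (bromoetherification) may compete with ring bromination. Oxidative addition into the doubly ortho-substituted, electron-rich bromide may then be slow and end in protodebromination. The fallback avoids both halogenation and cross-coupling; it sets out from compound 23 and comes back at compound 27. Phenol-directed ortho-formylation of 23 (MgCl2, Et3N, paraformaldehyde, MeCN, reflux) should give the B3 salicylaldehyde F5. MeTi(OiPr)3 (THF, −40 to 0 °C) should add to the aldehyde and not to the hindered ring A ketone, giving the B3 1-hydroxyethyl carbinol F6. Oxidation of F6 with MnO2 (CH2Cl2, rt) should give 27.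

**Further compounds**

F1 | step 10 | 1-{3-[(dimethylamino)methyl]-2,6-dihydroxy-4-methoxy-5-methylphenyl}ethanone | CC(=O)c1c(O)c(CN(C)C)c(OC)c(C)c1O
F2 | step 10 | 2-acetyl-3-hydroxy-5-methoxy-4-methyl-6-methylidenecyclohexa-2,4-dien-1-one | CC(=O)C1=C(O)C(C)=C(OC)C(=C)C1=O
F3 | step 10 | 1-[2,6-dihydroxy-4-methoxy-3-(3-methylbut-2-en-1-yl)phenyl]ethanone | CC(=O)c1c(O)cc(OC)c(CC=C(C)C)c1O
F4 | step 6 | 2-{[3-acetyl-6-methoxy-2,4-bis(methoxymethoxy)-5-methylphenyl]methylidene}cyclobutane-1,3-dione | O=C1CC(=O)C1=Cc1c(OCOC)c(C(C)=O)c(OCOC)c(C)c1OC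
F5 | step 11 | B3 formyl analogue of 23 (salicylaldehyde) | COc1c(C)c(OCOC)c(C(C)=O)c(OCOC)c1Cc1c(O[Si](C(C)C)(C(C)C)C(C)C)c(C=O)c(O)c(CC=C(C)C)c1OC
F6 | step 11 | B3 1-hydroxyethyl analogue of 23 (racemic carbinol) | COc1c(C)c(OCOC)c(C(C)=O)c(OCOC)c1Cc1c(O[Si](C(C)C)(C(C)C)C(C)C)c(C(C)O)c(O)c(CC=C(C)C)c1OC
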